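**Plan**

- Retrosynthetic cuts: the 8-O-benzyl bond and the C4 enol ether (masked ketone) come off last; the pyranone ring is cut at C2–C3 and C4–C4a; the O-aryl O-methyl acetal is cut at O1–C2.
- Enabling feature: C2 carries O1, the 3,4-dimethoxyphenyl ring and C3, so it is a latent O-aryl oxocarbenium carbon. C4 sits on the only unsubstituted A-ring carbon, ortho to O1. An aryl oxocarbenium ion plus a two-carbon ketene equivalent (ethoxyacetylene) therefore spans the whole heterocycle.
- Forward order: the A-ring phenol is made from 3,4,5-trimethoxyphenol (MOM ether, ortho-lithiation/borylation/oxidation, benzylation, MOM removal) and joined to the α-chloro methyl ether of veratraldehyde. The annulation closes the only new ring, followed by enol ether hydrolysis and hydrogenolysis.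
- Stereochemistry: C2 is the only stereocentre. It is set in the annulation, where both enantiomers of the acetal collapse to one planar oxocarbenium ion whose faces are differentiated by a chiral squaramide-bound triflate counter-anion. All later steps are non-basic and do not touch C2.
- Activation is aprotic (silyl triflate plus hindered pyridine), because a protic chiral acid and the liberated methanol would both add to ethoxyacetylene.

Key step: step 7

Assumption: the sense of induction of the chiral squaramide with this new ion pair cannot be predicted, so the catalyst antipode that gives the 2S product is chosen by a test reaction with both (equally accessible) enantiomers.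

**Route**

Step 1
Reactants: 1 3,4,5-trimethoxyphenol
Product: 2 1,2,3-trimethoxy-5-(methoxymethoxy)benzene
Conditions: MOMCl, i-Pr2NEt, CH2Cl2, 0 °C → rt
Reagents that add atoms: chloromethyl methyl ether, COCCl
Why: Williamson-type O-alkylation of the phenol gives the MOM ether, which protects O1 and serves as the directing group for the next step.

Step 2
Reactants: 2 1,2,3-trimethoxy-5-(methoxymethoxy)benzene
Product: 5 2,3,4-trimethoxy-6-(methoxymethoxy)phenol, via aryllithium 3 (not isolated), via dimethyl arylboronate 4 (not isolated)
Conditions: n-BuLi, THF, 0 °C; B(OMe)3, −78 °C → rt; AcOH, 30% aq. H2O2, 0 °C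
Reagents that add atoms: hydrogen peroxide, OO
Why: Directed ortho-metalation removes the ring hydrogen flanked by OMOM and OMe (the two ring hydrogens are equivalent), and borylation followed by peroxide oxidation (aryl shift from boron to oxygen) places the new hydroxyl on the carbon that becomes C8.

Step 3
Reactants: 5 2,3,4-trimethoxy-6-(methoxymethoxy)phenol
Product: 6 2-(benzyloxy)-3,4,5-trimethoxy-1-(methoxymethoxy)benzene
Conditions: BnBr, K2CO3, DMF, rt
Reagents that add atoms: benzyl bromide, BrCc1ccccc1
Why: Williamson ether synthesis on the phenoxide installs a benzyl group that is inert to the later acidic steps and removable at the end without base.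

Step 4
Reactants: 6 2-(benzyloxy)-3,4,5-trimethoxy-1-(methoxymethoxy)benzene
Product: 7 2-(benzyloxy)-3,4,5-trimethoxyphenol
Conditions: cat. HCl, MeOH, 40 °C
Reagents that add atoms: none
Why: Acid-catalysed acetal exchange with methanol cleaves the MOM ether selectively, while the benzyl and methyl aryl ethers are stable to dilute methanolic acid.

Step 5
Reactants: 8 3,4-dimethoxybenzaldehyde
Product: 9 4-(dimethoxymethyl)-1,2-dimethoxybenzene
Conditions: HC(OMe)3, cat. TsOH, MeOH, rt; Et3N quench
Reagents that add atoms: trimethyl orthoformate, COC(OC)OC; methanol, CO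
Why: Acid-catalysed acetalisation of the aldehyde is driven to completion by the orthoformate acting as water scavenger.

Step 6
Reactants: 7 2-(benzyloxy)-3,4,5-trimethoxyphenol; 9 4-(dimethoxymethyl)-1,2-dimethoxybenzene
Product: 11 rac-2-(benzyloxy)-1-[(3,4-dimethoxyphenyl)(methoxy)methoxy]-3,4,5-trimethoxybenzene, via α-chloro ether 10 (not isolated)
Conditions: (i) 9, AcCl, cat. SOCl2, CH2Cl2, 0 °C → rt, volatiles removed; (ii) 7, NaH, THF, 0 °C, then 10, −78 → 0 °C; Et3N-buffered work-up, basic alumina
Reagents that add atoms: none
Why: Acetyl chloride exchanges one methoxy group of the acetal for chloride, and the sodium phenoxide of 7 displaces it in a Williamson-type O-alkylation under basic conditions that the acid-labile mixed acetal tolerates; the product is racemic, which does not matter because this centre is erased on ionisation.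

Step 7
Reactants: 11 rac-2-(benzyloxy)-1-[(3,4-dimethoxyphenyl)(methoxy)methoxy]-3,4,5-trimethoxybenzene; 12 ethoxyacetylene
Product: 14 (2S)-8-(benzyloxy)-2-(3,4-dimethoxyphenyl)-4-ethoxy-5,6,7-trimethoxy-2H-chromene, via oxocarbenium triflate 13 (not isolated)
Conditions: chiral arylpyrrolidine tert-leucinamide squaramide (15 mol %), TMSOTf (1.2 equiv, added slowly), 2,6-di-tert-butyl-4-methylpyridine (1.5 equiv), 12 (3 equiv), t-BuOMe, −78 °C, dark; Et3N quench
Reagents that add atoms: none
Why: Proposed new method: the squaramide-bound silyl triflate silylates the more basic methoxy oxygen of 11 and expels MeOSiMe3, so both enantiomers of the acetal give the same O-aryl oxocarbenium ion 13, held as a contact ion pair with the chiral squaramide–triflate anion; the terminal carbon of ethoxyacetylene then attacks C2 (C2–C3), the resulting ethoxy-stabilised vinyl cation (ketene oxonium) at C4 is captured by the one unsubstituted A-ring carbon (C4–C4a), and the hindered pyridine removes the arenium proton. The closest known reactions are the Lewis-acid-promoted oxa-Povarov annulation of O-aryl oxocarbenium ions with alkenes, which gives chromans, and enantioselective additions of π-nucleophiles to oxocarbenium ions paired with hydrogen-bond-donor-bound anions; their combination with an ynol ether is not known. The pyran ring closes by a six-membered intramolecular Friedel–Crafts alkenylation in which C4a attacks the sp-hybridised C4 in the plane of the vinyl cation and the C3=C4 bond ends up inside the ring (overall a stepwise formal [4+2]). C2 is set in the C2–C3 bond-forming event, where the chiral anion complex blocks one face of the planar oxocarbenium ion; the catalyst antipode that leaves open the face leading to 2S is used. The step needs loss of methoxide rather than aryloxide (secured by the higher basicity and accessibility of the methoxy oxygen), closure at C4a faster than intermolecular arylation or triflate capture (secured by the penta-oxygenated ring held ortho to O1 with a single free position), and a medium free of protic acid so that neither the ynol ether nor the enol ether and C2–O1 bond of 14 are attacked (secured by silyl activation and the pyridine base).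

Step 8
Reactants: 14 (2S)-8-(benzyloxy)-2-(3,4-dimethoxyphenyl)-4-ethoxy-5,6,7-trimethoxy-2H-chromene
Product: 15 (2S)-8-(benzyloxy)-2-(3,4-dimethoxyphenyl)-5,6,7-trimethoxy-2,3-dihydro-4H-chromen-4-one
Conditions: 0.5 M aq. HCl, THF, 0 °C, dark
Reagents that add atoms: water, O
Why: Acid-catalysed enol ether hydrolysis proceeds by protonation at C3, addition of water to the C4 oxocarbenium ion and loss of ethanol; C2 is not involved, and cold dilute acid is too mild for retro-oxa-Michael opening of the flavanone.

Step 9
Reactants: 15 (2S)-8-(benzyloxy)-2-(3,4-dimethoxyphenyl)-5,6,7-trimethoxy-2,3-dihydro-4H-chromen-4-one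
Product: 16 (2S)-2-(3,4-dimethoxyphenyl)-8-hydroxy-5,6,7-trimethoxy-2,3-dihydro-4H-chromen-4-one
Conditions: H2 (1 atm), 10% Pd/C, EtOAc, rt
Reagents that add atoms: none
Why: Catalytic hydrogenolysis cleaves the aryl benzyl ether under neutral conditions, avoiding the base-induced chalcone ring-opening that would racemise C2; the reaction is stopped once 15 is consumed so that the C2–O1 bond and the ketone are left intact.

**Compound list**

1 | 3,4,5-trimethoxyphenol | COc1cc(O)cc(OC)c1OC | starting material
2 | 1,2,3-trimethoxy-5-(methoxymethoxy)benzene | COCOc1cc(OC)c(OC)c(OC)c1 | intermediate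
3 | [2,3,4-trimethoxy-6-(methoxymethoxy)phenyl]lithium | [Li]c1c(OCOC)cc(OC)c(OC)c1OC | intermediate
4 | dimethyl [2,3,4-trimethoxy-6-(methoxymethoxy)phenyl]boronate | COB(OC)c1c(OCOC)cc(OC)c(OC)c1OC | intermediate
5 | 2,3,4-trimethoxy-6-(methoxymethoxy)phenol | COCOc1cc(OC)c(OC)c(OC)c1O | intermediate
6 | 2-(benzyloxy)-3,4,5-trimethoxy-1-(methoxymethoxy)benzene | COCOc1cc(OC)c(OC)c(OC)c1OCc1ccccc1 | intermediate
7 | 2-(benzyloxy)-3,4,5-trimethoxyphenol | Oc1cc(OC)c(OC)c(OC)c1OCc1ccccc1 | intermediate
8 | 3,4-dimethoxybenzaldehyde | COc1ccc(C=O)cc1OC | starting material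
9 | 4-(dimethoxymethyl)-1,2-dimethoxybenzene | COC(OC)c1ccc(OC)c(OC)c1 | intermediate
10 | rac-4-[chloro(methoxy)methyl]-1,2-dimethoxybenzene | COC(Cl)c1ccc(OC)c(OC)c1 | intermediate
11 | rac-2-(benzyloxy)-1-[(3,4-dimethoxyphenyl)(methoxy)methoxy]-3,4,5-trimethoxybenzene | COC(Oc1cc(OC)c(OC)c(OC)c1OCc1ccccc1)c1ccc(OC)c(OC)c1 | intermediate
12 | ethoxyacetylene | C#COCC | starting material
13 | [2-(benzyloxy)-3,4,5-trimethoxyphenyl][(3,4-dimethoxyphenyl)methylidene]oxonium trifluoromethanesulfonate | COc1ccc(C=[O+]c2cc(OC)c(OC)c(OC)c2OCc2ccccc2)cc1OC.[O-]S(=O)(=O)C(F)(F)F | intermediate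
14 | (2S)-8-(benzyloxy)-2-(3,4-dimethoxyphenyl)-4-ethoxy-5,6,7-trimethoxy-2H-chromene | COc1ccc([C@@H]2C=C(OCC)c3c(c(OCc4ccccc4)c(OC)c(OC)c3OC)O2)cc1OC | intermediate
15 | (2S)-8-(benzyloxy)-2-(3,4-dimethoxyphenyl)-5,6,7-trimethoxy-2,3-dihydro-4H-chromen-4-one | COc1ccc([C@@H]2CC(=O)c3c(c(OCc4ccccc4)c(OC)c(OC)c3OC)O2)cc1OC | intermediate
16 | (2S)-2-(3,4-dimethoxyphenyl)-8-hydroxy-5,6,7-trimethoxy-2,3-dihydro-4H-chromen-4-one | COc1ccc([C@@H]2CC(=O)c3c(c(O)c(OC)c(OC)c3OC)O2)cc1OC | target

**Step count and risks**

Total step count: 9.
Longest linear sequence: 8 steps (steps 1–4 and 6–9, from 1 to 16); step 5 is a one-step side branch from 8.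

Steps most likely to fail:

1. Step 7 (Proposed new method). What may go wrong:
   - the chiral ion pair may discriminate the two faces of the oxocarbenium ion poorly, or unbound silyl triflate may drive a racemic background reaction;
   - the cation may be lost to intermolecular arylation, or the ynol ether to oligomerisation;
   - the configuration may erode by re-ionisation of the C2–O1 bond of the product;
   - the pyridinium triflate by-product may bind the squaramide and stop turnover.

   The fallback uses known chemistry, sets out from 6 and returns at 15. Ortho-lithiation of 6 at its one ring hydrogen (n-BuLi, THF, 0 °C) and acylation with N-methoxy-N-methylacetamide should give 1-[3-(benzyloxy)-4,5,6-trimethoxy-2-(methoxymethoxy)phenyl]ethan-1-one F1. Methanolic HCl then removes the MOM group to give 1-[3-(benzyloxy)-2-hydroxy-4,5,6-trimethoxyphenyl]ethan-1-one F2. Condensation with DMF dimethyl acetal gives (E)-1-[3-(benzyloxy)-2-hydroxy-4,5,6-trimethoxyphenyl]-3-(dimethylamino)prop-2-en-1-one F3, which on treatment with acid closes to 8-(benzyloxy)-5,6,7-trimethoxy-4H-chromen-4-one F4. A Pd(II)/tert-butyl-pyridine-oxazoline-catalysed asymmetric conjugate addition of 3,4-dimethoxyphenylboronic acid to F4, with the ligand antipode that gives 2S, then delivers 15. Step 9 follows unchanged.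

2. Step 6. The α-chloro ether may decompose before O-alkylation, the electron-rich ring may be C-alkylated instead, or the mixed acetal may hydrolyse or disproportionate on isolation. The fallback sets out from 7 and returns at 11. Williamson etherification of 7 with 3,4-dimethoxybenzyl chloride (K2CO3, DMF) gives 2-(benzyloxy)-1-[(3,4-dimethoxyphenyl)methoxy]-3,4,5-trimethoxybenzene F5. Oxidative benzylic C–H methoxylation of F5 with DDQ in CH2Cl2/MeOH buffered with NaHCO3 then gives 11 by hydride abstraction and capture of the cation by methanol, so no α-chloro ether is handled.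

3. Step 2. Lithiation may be incomplete, or the very electron-rich ring may be over-oxidised towards a quinone during the peroxide step. The fallback sets out from 1 and returns at 5. Magnesium-mediated ortho-formylation of 1 (MgCl2, Et3N, paraformaldehyde, MeCN, reflux) gives 6-hydroxy-2,3,4-trimethoxybenzaldehyde F6. Protection with MOMCl/i-Pr2NEt gives 2,3,4-trimethoxy-6-(methoxymethoxy)benzaldehyde F7. Baeyer–Villiger (Dakin-type) oxidation with mCPBA in CH2Cl2 gives 2,3,4-trimethoxy-6-(methoxymethoxy)phenyl formate F8, which is cleaved with K2CO3 in MeOH to 5.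

**Further compounds**

F1 | step 7 | 1-[3-(benzyloxy)-4,5,6-trimethoxy-2-(methoxymethoxy)phenyl]ethan-1-one | CC(=O)c1c(OCOC)c(OCc2ccccc2)c(OC)c(OC)c1OC
F2 | step 7 | 1-[3-(benzyloxy)-2-hydroxy-4,5,6-trimethoxyphenyl]ethan-1-one | CC(=O)c1c(O)c(OCc2ccccc2)c(OC)c(OC)c1OC
F3 | step 7 | (E)-1-[3-(benzyloxy)-2-hydroxy-4,5,6-trimethoxyphenyl]-3-(dimethylamino)prop-2-en-1-one | CN(C)/C=C/C(=O)c1c(O)c(OCc2ccccc2)c(OC)c(OC)c1OC
F4 | step 7 | 8-(benzyloxy)-5,6,7-trimethoxy-4H-chromen-4-one | O=c1ccoc2c(OCc3ccccc3)c(OC)c(OC)c(OC)c12
F5 | step 6 | 2-(benzyloxy)-1-[(3,4-dimethoxyphenyl)methoxy]-3,4,5-trimethoxybenzene | COc1ccc(COc2cc(OC)c(OC)c(OC)c2OCc2ccccc2)cc1OC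
F6 | step 2 | 6-hydroxy-2,3,4-trimethoxybenzaldehyde | O=Cc1c(O)cc(OC)c(OC)c1OC
F7 | step 2 | 2,3,4-trimethoxy-6-(methoxymethoxy)benzaldehyde | O=Cc1c(OCOC)cc(OC)c(OC)c1OC
F8 | step 2 | 2,3,4-trimethoxy-6-(methoxymethoxy)phenyl formate | O=COc1c(OCOC)cc(OC)c(OC)c1OC
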